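**Retrosynthetic overview**
- The target comes from chemoselective reduction of the corresponding diaryl ether aldehyde (CHO to CH2OH on ring B).
- The diaryl ether C–O bond comes from an SNAr reaction: symmetric methyl 2,6-dihydroxy-4-methylbenzoate (ring A, bought) displaces fluoride from 2-fluoro-5-methoxy-3-(prenyloxy)benzaldehyde (ring B), activated by the ortho formyl group.
- The ring B fluoride comes from O-prenylation of 2-fluoro-3-hydroxy-5-methoxybenzaldehyde, itself made by C–H borylation/oxidation next to fluorine of 2-fluoro-5-methoxybenzaldehyde (masked as its dioxolane).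
- No ring is formed: both benzene rings are bought; ring B is functionalised first, then joined to ring A, and the aldehyde is reduced last.

Assumption: the target has no stereocentre and no stereogenic double bond, so it is achiral and is made as the single compound drawn.

**Step 1**
Reactants: 1 2-fluoro-5-methoxybenzaldehyde; 2 ethylene glycol
Product: 3 2-(2-fluoro-5-methoxyphenyl)-1,3-dioxolane
Conditions: ethylene glycol (3 equiv), p-TsOH·H2O (cat.), toluene, reflux, Dean–Stark
Reagents that add atoms: ethylene glycol (2), OCCO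
Why: Acid-catalysed acetalisation with azeotropic removal of water masks the aldehyde, which would otherwise be reduced by the B–H species of the next step; no stereocentre is formed.

**Step 2**
Reactants: 3 2-(2-fluoro-5-methoxyphenyl)-1,3-dioxolane; 4 bis(pinacolato)diboron (B2pin2)
Product: 7 2-fluoro-3-hydroxy-5-methoxybenzaldehyde, via pinacol boronate 5 (not isolated), via hydroxy dioxolane 6 (not isolated)
Conditions: [Ir(OMe)(cod)]2 (1.5 mol%), 4,4'-di-tert-butyl-2,2'-bipyridine (3 mol%), B2pin2 (0.6 equiv), THF, 80 °C; then NaOH, 30% H2O2, THF/H2O, 0 °C to rt; Na2S2O3 quench; then 2 M HCl, rt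
Reagents that add atoms: hydrogen peroxide, OO; water, O
Why: Iridium-catalysed C–H borylation is sterically controlled and takes the C–H next to the small fluorine rather than the two C–H bonds ortho to methoxy, after which boronate oxidation (aryl shift from boron to peroxide oxygen) gives the phenol and acid-catalysed acetal hydrolysis frees the aldehyde.

**Step 3**
Reactants: 7 2-fluoro-3-hydroxy-5-methoxybenzaldehyde; 8 prenyl bromide (1-bromo-3-methylbut-2-ene)
Product: 9 2-fluoro-5-methoxy-3-[(3-methylbut-2-en-1-yl)oxy]benzaldehyde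
Conditions: prenyl bromide (1.2 equiv), K2CO3 (1.5 equiv), DMF, rt
Reagents that add atoms: prenyl bromide (8), CC(C)=CCBr
Why: Williamson ether synthesis, an SN2 reaction of the phenoxide on the primary allylic bromide, which is much faster at room temperature than any attack on the aryl fluoride.

**Step 4**
Reactants: 9 2-fluoro-5-methoxy-3-[(3-methylbut-2-en-1-yl)oxy]benzaldehyde; 10 methyl 2,6-dihydroxy-4-methylbenzoate
Product: 11 methyl 2-{2-formyl-4-methoxy-6-[(3-methylbut-2-en-1-yl)oxy]phenoxy}-6-hydroxy-4-methylbenzoate
Conditions: 10 (1.5 equiv), Cs2CO3 (2.5 equiv), DMSO, 100 °C, N2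
Reagents that add atoms: methyl 2,6-dihydroxy-4-methylbenzoate (10), COC(=O)c1c(O)cc(C)cc1O
Why: Nucleophilic aromatic substitution (addition–elimination through a Meisenheimer complex stabilised by the ortho formyl group); the two hydroxyls of 10 are equivalent by symmetry and the one left over is tied up in a hydrogen bond to the ester, so mono-arylation results.

**Step 5**
Reactants: 11 methyl 2-{2-formyl-4-methoxy-6-[(3-methylbut-2-en-1-yl)oxy]phenoxy}-6-hydroxy-4-methylbenzoate
Product: 12 methyl 2-hydroxy-6-{2-(hydroxymethyl)-4-methoxy-6-[(3-methylbut-2-en-1-yl)oxy]phenoxy}-4-methylbenzoate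
Conditions: NaBH4 (1 equiv), MeOH/THF, 0 °C, 20 min; aq NH4Cl
Reagents that add atoms: none
Why: Chemoselective borohydride reduction of the aryl aldehyde, which leaves the hindered, hydrogen-bonded salicylate ester and the trisubstituted alkene untouched; the product is achiral, so no stereocontrol is needed.

**Compound list**
1 | 2-fluoro-5-methoxybenzaldehyde | COc1ccc(F)c(C=O)c1 | starting material
2 | ethylene glycol | OCCO | starting material
3 | 2-(2-fluoro-5-methoxyphenyl)-1,3-dioxolane | COc1ccc(F)c(C2OCCO2)c1 | intermediate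
4 | bis(pinacolato)diboron | CC1(C)OB(OC1(C)C)B1OC(C)(C)C(C)(C)O1 | starting material
5 | 2-[3-(1,3-dioxolan-2-yl)-2-fluoro-5-methoxyphenyl]-4,4,5,5-tetramethyl-1,3,2-dioxaborolane | COc1cc(B2OC(C)(C)C(C)(C)O2)c(F)c(C2OCCO2)c1 | intermediate (not isolated)
6 | 3-(1,3-dioxolan-2-yl)-2-fluoro-5-methoxyphenol | COc1cc(O)c(F)c(C2OCCO2)c1 | intermediate (not isolated)
7 | 2-fluoro-3-hydroxy-5-methoxybenzaldehyde | COc1cc(O)c(F)c(C=O)c1 | intermediate
8 | prenyl bromide (1-bromo-3-methylbut-2-ene) | CC(C)=CCBr | starting material
9 | 2-fluoro-5-methoxy-3-[(3-methylbut-2-en-1-yl)oxy]benzaldehyde | COc1cc(OCC=C(C)C)c(F)c(C=O)c1 | intermediate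
10 | methyl 2,6-dihydroxy-4-methylbenzoate | COC(=O)c1c(O)cc(C)cc1O | starting material
11 | methyl 2-{2-formyl-4-methoxy-6-[(3-methylbut-2-en-1-yl)oxy]phenoxy}-6-hydroxy-4-methylbenzoate | COC(=O)c1c(O)cc(C)cc1Oc1c(C=O)cc(OC)cc1OCC=C(C)C | intermediate
12 | methyl 2-hydroxy-6-{2-(hydroxymethyl)-4-methoxy-6-[(3-methylbut-2-en-1-yl)oxy]phenoxy}-4-methylbenzoate | COC(=O)c1c(O)cc(C)cc1Oc1c(CO)cc(OC)cc1OCC=C(C)C | target

**Totals**
Total step count: 5. Longest linear sequence: 5 steps (1 → 3 → 7 → 9 → 11 → 12).

**Steps most likely to fail, with fallbacks**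

(1) Step 4 is the weakest point. The fluoride of 9 is activated only by the ortho formyl group and is deactivated by alkoxy groups ortho and para to it. The phenoxide of 10 is a weak, hydrogen-bonded nucleophile. Forcing the temperature risks bis-arylation and thermal damage to the prenyl ether. The fallback makes the substitution intramolecular (a depside Smiles rearrangement); it sets out from 9 and comes back at 11. Compound 9 is treated with the sodium alkoxide of 2-(methylsulfonyl)ethanol (NaH, DMF, 0 °C to rt; substitution of fluoride, then loss of methyl vinyl sulfone) to give the phenol 2-hydroxy-5-methoxy-3-[(3-methylbut-2-en-1-yl)oxy]benzaldehyde F1. F1 is esterified with commercial 2,6-dihydroxy-4-methylbenzoic acid (Cc1cc(O)c(C(=O)O)c(O)c1; DCC, cat. DMAP, CH2Cl2) to the depside 2-formyl-4-methoxy-6-[(3-methylbut-2-en-1-yl)oxy]phenyl 2,6-dihydroxy-4-methylbenzoate F2. K2CO3 in DMSO (rt to 60 °C) then lets a ring A phenoxide attack the ester-bearing carbon of ring B through a six-membered spiro Meisenheimer intermediate and expel the carboxylate. This gives 2-{2-formyl-4-methoxy-6-[(3-methylbut-2-en-1-yl)oxy]phenoxy}-6-hydroxy-4-methylbenzoic acid F3. Selective alkylation of the carboxylate (MeI, KHCO3, DMF, rt) returns 11.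

(2) Step 2 can fail through incomplete regiocontrol of the borylation (some attack ortho to methoxy), protodeboronation of the ortho-fluoro boronate, or over-oxidation if peroxide survives into the acidic unmasking. The fallback replaces catalytic C–H borylation by acidity-controlled deprotonation next to fluorine; it sets out from 3 and comes back at 7. Compound 3 is metalated with lithium 2,2,6,6-tetramethylpiperidide (THF, −78 °C) and quenched with B(OMe)3; mild aqueous work-up gives [3-(1,3-dioxolan-2-yl)-2-fluoro-5-methoxyphenyl]boronic acid F4. Oxidation with NaOH/H2O2 gives 6, and 2 M HCl then hydrolyses the acetal to 7.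

(3) Step 3 is the least risky of the three. The concern is that the phenoxide of 7 shares the flask with formyl-activated aryl fluorides (7 and 9), which can cost material through intermolecular SNAr if the alkylation is slow or warmed. The fallback changes the order so that the alkylation is done while the aldehyde is still masked and the fluoride is unactivated; it sets out from 6 and comes back at 9. The step 2 sequence is stopped before the acid treatment and 6 is isolated. Alkylation of 6 with 8 (K2CO3, DMF, rt) gives 2-{2-fluoro-5-methoxy-3-[(3-methylbut-2-en-1-yl)oxy]phenyl}-1,3-dioxolane F5. Mild acetal hydrolysis (pyridinium p-toluenesulfonate, acetone/H2O, 40 °C) gives 9.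

**Further compounds**
F1 | step 4 | 2-hydroxy-5-methoxy-3-[(3-methylbut-2-en-1-yl)oxy]benzaldehyde | O=Cc1cc(OC)cc(OCC=C(C)C)c1O
F2 | step 4 | 2-formyl-4-methoxy-6-[(3-methylbut-2-en-1-yl)oxy]phenyl 2,6-dihydroxy-4-methylbenzoate | Cc1cc(O)c(C(=O)Oc2c(C=O)cc(OC)cc2OCC=C(C)C)c(O)c1
F3 | step 4 | 2-{2-formyl-4-methoxy-6-[(3-methylbut-2-en-1-yl)oxy]phenoxy}-6-hydroxy-4-methylbenzoic acid | OC(=O)c1c(O)cc(C)cc1Oc1c(C=O)cc(OC)cc1OCC=C(C)C
F4 | step 2 | [3-(1,3-dioxolan-2-yl)-2-fluoro-5-methoxyphenyl]boronic acid | COc1cc(B(O)O)c(F)c(C2OCCO2)c1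
F5 | step 3 | 2-{2-fluoro-5-methoxy-3-[(3-methylbut-2-en-1-yl)oxy]phenyl}-1,3-dioxolane | COc1cc(OCC=C(C)C)c(F)c(C2OCCO2)c1
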